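**Plan**

1. Numbering (aryltetralin): ring A is the fused arene C4a–C8a, with 6-OH para to C8a and 7-OMe para to C4a. Ring B is C1–C4, ring C is the guaiacyl group on C1, and C9/C9′ are the CH2OH carbons on C2/C3.
2. The retrosynthesis cuts C2–C3 (ring B) first, then C1–C1′ (ring C to the diarylmethine), then C8a–C1. The customary C1–C8a Friedel–Crafts closure is not used.
3. Enabling feature: C2 and C3 both carry CH2OH, so ring B contains a succinate C9–C2–C3–C9′ whose central bond joins two ester α-carbons. Both chains sit ortho to each other on ring A (C8a and C4a), so a bis-enolate of the open form can close a six-membered ring.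
4. Forward order: ring A is bought with C4–C3–C9′ attached. Bromination para to O-6 marks C8a, a Heck reaction adds C1–C2–C9, conjugate arylation adds ring C, and oxidative enolate coupling closes ring B last.
5. Stereochemistry: C1 is set by catalysis (Rh/chiral diene). C2 and C3 are relayed from C1 in the ring closure (A1,3 strain, half-chair) and then secured by base equilibration to the all-equatorial 1,2-trans-2,3-trans diester.

Key step: step 6

Remark: the SMILES places the ring A hydroxyl para to C8a (6-OH, 7-OMe), so ring A comes from the isovanillyl series and ring C from the vanillyl series.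

Assumption: the Rh/(R,R)-Ph-bod* catalyst is taken to deliver aryl to the α-re face of (E)-enoate 6, as in the accepted model, which gives (S)-8. If the sense were opposite, the (S,S)-ligand would be used.

**Step 1**
Reactants: 1 3-(3-hydroxy-4-methoxyphenyl)propanoic acid
Product: 2 methyl 3-(3-hydroxy-4-methoxyphenyl)propanoate
Conditions: MeOH, H2SO4 (cat.), reflux
Reagents that add atoms: methanol, CO
Why: Fischer esterification of an unhindered acid leaves the phenol untouched and involves no stereocenter.

**Step 2**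
Reactants: 2 methyl 3-(3-hydroxy-4-methoxyphenyl)propanoate
Product: 3 methyl 3-[3-(benzyloxy)-4-methoxyphenyl]propanoate
Conditions: BnBr, K2CO3, DMF, 60 °C
Reagents that add atoms: benzyl bromide, BrCc1ccccc1
Why: Williamson ether synthesis on the only acidic OH gives a benzyl cap that keeps the phenol from being oxidised in step 6 and leaves by hydrogenolysis in step 9.

**Step 3**
Reactants: 3 methyl 3-[3-(benzyloxy)-4-methoxyphenyl]propanoate
Product: 4 methyl 3-[5-(benzyloxy)-2-bromo-4-methoxyphenyl]propanoate
Conditions: NBS, MeCN, 0 °C to rt, dark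
Reagents that add atoms: N-bromosuccinimide, O=C1CCC(=O)N1Br
Why: Electrophilic aromatic bromination goes para to the benzyloxy group and ortho to the chain, as is general for 4-alkyl-1,2-dialkoxybenzenes, which marks C8a para to O-6.

**Step 4**
Reactants: 4 methyl 3-[5-(benzyloxy)-2-bromo-4-methoxyphenyl]propanoate; 5 methyl acrylate
Product: 6 methyl (E)-3-[4-(benzyloxy)-5-methoxy-2-(3-methoxy-3-oxopropyl)phenyl]prop-2-enoate
Conditions: Pd(OAc)2 (cat.), P(o-tol)3 (cat.), NaOAc, DMAc, 120 °C
Reagents that add atoms: none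
Why: The Mizoroki–Heck reaction of an aryl bromide with an acrylate gives the (E)-cinnamate by syn insertion and syn β-hydride elimination, and the saturated ester and benzyl ether are inert.

**Step 5**
Reactants: 6 methyl (E)-3-[4-(benzyloxy)-5-methoxy-2-(3-methoxy-3-oxopropyl)phenyl]prop-2-enoate; 7 [4-(benzyloxy)-3-methoxyphenyl]boronic acid
Product: 8 methyl (3S)-3-[4-(benzyloxy)-3-methoxyphenyl]-3-[4-(benzyloxy)-5-methoxy-2-(3-methoxy-3-oxopropyl)phenyl]propanoate
Conditions: [RhCl(C2H4)2]2 (cat.), (R,R)-Ph-bod* [(1R,4R)-2,5-diphenylbicyclo[2.2.2]octa-2,5-diene] (cat.), KOH (cat.), dioxane/H2O, 50 °C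
Reagents that add atoms: none
Why: In this Hayashi–Miyaura asymmetric 1,4-addition, a type established for cinnamates giving 3,3-diarylpropanoates, the aryl-Rh(I)/diene complex inserts the (E)-enoate on its α-re face and water protonates the oxa-π-allyl rhodium, which sets C1 as (S).

**Step 6**
Reactants: 8 methyl (3S)-3-[4-(benzyloxy)-3-methoxyphenyl]-3-[4-(benzyloxy)-5-methoxy-2-(3-methoxy-3-oxopropyl)phenyl]propanoate
Product: 10 dimethyl (1S)-6-(benzyloxy)-1-[4-(benzyloxy)-3-methoxyphenyl]-7-methoxy-1,2,3,4-tetrahydronaphthalene-2,3-dicarboxylate (mixture of C2/C3 epimers), via dilithium bis-enolate 9 (not isolated)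
Conditions: LDA (2.3 equiv, commercial solution), THF, −78 °C, high dilution; then anhydrous CuBr2 (2.3 equiv), −78 to 0 °C
Reagents that add atoms: none
Why: Double deprotonation gives bis-enolate 9, Cu(II) oxidises one enolate to an α-ester radical (or its copper-bound equivalent), this carbon bonds to the α-carbon of the second enolate, and a second Cu(II) removes the remaining electron, so C2–C3 forms with net loss of two electrons. The closest known reaction type is the copper(II)-mediated oxidative coupling of ester enolates to succinates, in its intramolecular form on α,ω-diester bis-enolates that gives cycloalkane-1,2-dicarboxylates. Ring B closes in a 6-exo-trig mode, because the acceptor enolate C=C stays outside the new ring. C2 is controlled by C1: A1,3 strain holds H-1 in the plane of the C2 enolate, ring A (which carries the tether to C3) covers one face and ring C the other, so C3 must bond anti to ring C, which is the 1,2-trans relation. C3 is controlled by the half-chair transition state, in which its ester unit takes the pseudo-equatorial site (2,3-trans), and any leakage to other epimers is corrected in step 7 because C1 is not touched. The step needs ring closure to win over dimerisation, seven-membered Dieckmann closure and arene oxidation, which the ortho placement of both chains on C4a/C8a, high dilution at low temperature and the benzyl caps on both phenols should secure.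

**Step 7**
Reactants: 10 dimethyl (1S)-6-(benzyloxy)-1-[4-(benzyloxy)-3-methoxyphenyl]-7-methoxy-1,2,3,4-tetrahydronaphthalene-2,3-dicarboxylate (mixture of C2/C3 epimers)
Product: 11 dimethyl (1S,2R,3R)-6-(benzyloxy)-1-[4-(benzyloxy)-3-methoxyphenyl]-7-methoxy-1,2,3,4-tetrahydronaphthalene-2,3-dicarboxylate
Conditions: NaOMe (cat.), MeOH, reflux
Reagents that add atoms: none
Why: Base-mediated epimerisation through the ester enolates equilibrates only C2 and C3 and should funnel all epimers to the all-equatorial 1,2-trans-2,3-trans diester, while the non-acidic diarylmethine C1 keeps the absolute configuration.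

**Step 8**
Reactants: 11 dimethyl (1S,2R,3R)-6-(benzyloxy)-1-[4-(benzyloxy)-3-methoxyphenyl]-7-methoxy-1,2,3,4-tetrahydronaphthalene-2,3-dicarboxylate
Product: 12 [(1S,2R,3R)-6-(benzyloxy)-1-[4-(benzyloxy)-3-methoxyphenyl]-7-methoxy-1,2,3,4-tetrahydronaphthalene-2,3-diyl]dimethanol
Conditions: LiAlH4, THF, 0 °C to rt; aqueous NaOH work-up
Reagents that add atoms: none
Why: Hydride reduction of both esters to primary alcohols outruns any enolisation, so C2 and C3 are retained, and the aryl ethers are inert.

**Step 9**
Reactants: 12 [(1S,2R,3R)-6-(benzyloxy)-1-[4-(benzyloxy)-3-methoxyphenyl]-7-methoxy-1,2,3,4-tetrahydronaphthalene-2,3-diyl]dimethanol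
Product: 13 (1S,2R,3R)-1-(4-hydroxy-3-methoxyphenyl)-2,3-bis(hydroxymethyl)-7-methoxy-1,2,3,4-tetrahydronaphthalen-6-ol (target)
Conditions: H2 (1 atm), 10% Pd/C, EtOAc/MeOH, rt
Reagents that add atoms: none
Why: Catalytic hydrogenolysis cleaves only the two O-benzyl bonds, since the C1 diarylmethine has no benzylic heteroatom and the primary alcohols are not benzylic.

**Compound list**

1 | 3-(3-hydroxy-4-methoxyphenyl)propanoic acid | COc1ccc(CCC(=O)O)cc1O | starting material
2 | methyl 3-(3-hydroxy-4-methoxyphenyl)propanoate | COC(=O)CCc1ccc(OC)c(O)c1 | intermediate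
3 | methyl 3-[3-(benzyloxy)-4-methoxyphenyl]propanoate | COC(=O)CCc1ccc(OC)c(OCc2ccccc2)c1 | intermediate
4 | methyl 3-[5-(benzyloxy)-2-bromo-4-methoxyphenyl]propanoate | COC(=O)CCc1cc(OCc2ccccc2)c(OC)cc1Br | intermediate
5 | methyl acrylate | C=CC(=O)OC | starting material
6 | methyl (E)-3-[4-(benzyloxy)-5-methoxy-2-(3-methoxy-3-oxopropyl)phenyl]prop-2-enoate | COC(=O)/C=C/c1cc(OC)c(OCc2ccccc2)cc1CCC(=O)OC | intermediate
7 | [4-(benzyloxy)-3-methoxyphenyl]boronic acid | COc1cc(B(O)O)ccc1OCc1ccccc1 | starting material
8 | methyl (3S)-3-[4-(benzyloxy)-3-methoxyphenyl]-3-[4-(benzyloxy)-5-methoxy-2-(3-methoxy-3-oxopropyl)phenyl]propanoate | COc1cc([C@H](CC(=O)OC)c2cc(OC)c(OCc3ccccc3)cc2CCC(=O)OC)ccc1OCc1ccccc1 | intermediate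
9 | dilithium bis-enolate of 8 | COc1cc([C@H](C=C([O-])OC)c2cc(OC)c(OCc3ccccc3)cc2CC=C([O-])OC)ccc1OCc1ccccc1.[Li+].[Li+] | intermediate
10 | dimethyl (1S)-6-(benzyloxy)-1-[4-(benzyloxy)-3-methoxyphenyl]-7-methoxy-1,2,3,4-tetrahydronaphthalene-2,3-dicarboxylate (mixture of C2/C3 epimers) | COc1cc([C@H]2c3cc(OC)c(OCc4ccccc4)cc3CC(C(=O)OC)C2C(=O)OC)ccc1OCc1ccccc1 | intermediate
11 | dimethyl (1S,2R,3R)-6-(benzyloxy)-1-[4-(benzyloxy)-3-methoxyphenyl]-7-methoxy-1,2,3,4-tetrahydronaphthalene-2,3-dicarboxylate | COc1cc([C@H]2c3cc(OC)c(OCc4ccccc4)cc3C[C@@H](C(=O)OC)[C@@H]2C(=O)OC)ccc1OCc1ccccc1 | intermediate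
12 | [(1S,2R,3R)-6-(benzyloxy)-1-[4-(benzyloxy)-3-methoxyphenyl]-7-methoxy-1,2,3,4-tetrahydronaphthalene-2,3-diyl]dimethanol | COc1cc([C@H]2c3cc(OC)c(OCc4ccccc4)cc3C[C@@H](CO)[C@@H]2CO)ccc1OCc1ccccc1 | intermediate
13 | (1S,2R,3R)-1-(4-hydroxy-3-methoxyphenyl)-2,3-bis(hydroxymethyl)-7-methoxy-1,2,3,4-tetrahydronaphthalen-6-ol | COc1cc([C@H]2c3cc(OC)c(O)cc3C[C@@H](CO)[C@@H]2CO)ccc1O | target

Total step count: 9. Longest linear sequence: 9 steps (1 to 13).

**Steps most likely to fail**

**Step 6.**
- What may go wrong: the oxidised enolate may be diverted before C2–C3 bonding. Possible diversions are intermolecular coupling, 1,5-hydrogen transfer from the doubly benzylic C1–H to a C3-centred radical (which would erode C1), and α-bromination followed by loss of HBr towards a cinnamate.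
- Fallback: a polar ring contraction that avoids radicals, setting out from 8.
- Dieckmann condensation (KOtBu, toluene, high dilution) should give the seven-membered β-keto ester methyl (9S)-3-(benzyloxy)-9-[4-(benzyloxy)-3-methoxyphenyl]-2-methoxy-7-oxo-6,7,8,9-tetrahydro-5H-benzo[7]annulene-6-carboxylate F1.
- Chlorination at the doubly activated carbon (NCS, CH2Cl2) gives the corresponding methyl 6-chloro-7-oxo-benzo[7]annulene-6-carboxylate F2.
- NaOMe in MeOH then triggers a Favorskii ring contraction. A cyclopropanone forms between the former C2 and C3 and opens towards the ester-stabilised carbanion, which makes the C2–C3 bond and comes back to the route at 10.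

**Step 5.**
- What may go wrong: insertion into an electron-rich, ortho-substituted cinnamate may be slow, protodeboronation may compete, and facial selectivity may be poor.
- Fallback: the stereocenter is made by enantioselective reduction instead of arylation, setting out from 6.
- A second Mizoroki–Heck reaction with 1-(benzyloxy)-4-iodo-2-methoxybenzene (Pd(OAc)2, NaOAc, DMAc) places the incoming ring C trans to the ester. This gives methyl (Z)-3-[4-(benzyloxy)-3-methoxyphenyl]-3-[4-(benzyloxy)-5-methoxy-2-(3-methoxy-3-oxopropyl)phenyl]prop-2-enoate F3.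
- Iridium/N,P-catalysed asymmetric hydrogenation of this geometrically defined β,β-diarylacrylate, with the ligand antipode chosen for the (S)-product, leaves the benzyl ethers intact and comes back to the route at 8.

**Step 7.**
- What may go wrong: the thermodynamic bias may be insufficient, because the 1,2-cis-2,3-trans epimer with a pseudo-axial ring C may stay populated.
- Fallback: control of C2/C3 is moved from thermodynamics to auxiliaries, setting out from 8.
- LiOH saponification gives (3S)-3-[4-(benzyloxy)-3-methoxyphenyl]-3-[4-(benzyloxy)-2-(2-carboxyethyl)-5-methoxyphenyl]propanoic acid F4.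
- Pivaloyl chloride/Et3N followed by lithiated (S)-4-isopropyl-1,3-oxazolidin-2-one gives the bis[(4S)-4-isopropyl-2-oxo-oxazolidin-3-yl] imide of the open diacid F5.
- Oxidative coupling of its bis-enolate (LDA, then a Cu(II) salt) should give the (1S,2R,3R)-tetralin-2,3-dicarbonyl bis[(4S)-4-isopropyl-oxazolidin-2-one] F6. Both auxiliaries shield the faces that lead to (2R,3R), which is matched with the bias from C1.
- LiBH4 reduction releases the auxiliaries and comes back to the route at 12.

**Further compounds**

F1 | step 6 | methyl (9S)-3-(benzyloxy)-9-[4-(benzyloxy)-3-methoxyphenyl]-2-methoxy-7-oxo-6,7,8,9-tetrahydro-5H-benzo[7]annulene-6-carboxylate | COc1cc([C@@H]2CC(=O)C(C(=O)OC)Cc3cc(OCc4ccccc4)c(OC)cc32)ccc1OCc1ccccc1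
F2 | step 6 | methyl (9S)-3-(benzyloxy)-9-[4-(benzyloxy)-3-methoxyphenyl]-6-chloro-2-methoxy-7-oxo-6,7,8,9-tetrahydro-5H-benzo[7]annulene-6-carboxylate | COc1cc([C@@H]2CC(=O)C(Cl)(C(=O)OC)Cc3cc(OCc4ccccc4)c(OC)cc32)ccc1OCc1ccccc1
F3 | step 5 | methyl (Z)-3-[4-(benzyloxy)-3-methoxyphenyl]-3-[4-(benzyloxy)-5-methoxy-2-(3-methoxy-3-oxopropyl)phenyl]prop-2-enoate | COC(=O)/C=C(/c1ccc(OCc2ccccc2)c(OC)c1)c1cc(OC)c(OCc2ccccc2)cc1CCC(=O)OC
F4 | step 7 | (3S)-3-[4-(benzyloxy)-3-methoxyphenyl]-3-[4-(benzyloxy)-2-(2-carboxyethyl)-5-methoxyphenyl]propanoic acid | COc1cc([C@H](CC(=O)O)c2cc(OC)c(OCc3ccccc3)cc2CCC(=O)O)ccc1OCc1ccccc1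
F5 | step 7 | bis[(4S)-4-isopropyl-2-oxo-oxazolidin-3-yl] imide of the open diacid | COc1cc([C@H](CC(=O)N2[C@@H](C(C)C)COC2=O)c2cc(OC)c(OCc3ccccc3)cc2CCC(=O)N2[C@@H](C(C)C)COC2=O)ccc1OCc1ccccc1
F6 | step 7 | (1S,2R,3R)-tetralin-2,3-dicarbonyl bis[(4S)-4-isopropyl-oxazolidin-2-one] | COc1cc([C@H]2c3cc(OC)c(OCc4ccccc4)cc3C[C@@H](C(=O)N3[C@@H](C(C)C)COC3=O)[C@@H]2C(=O)N2[C@@H](C(C)C)COC2=O)ccc1OCc1ccccc1
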